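**Retrosynthetic overview**
- The target comes from a trans-fused hydroazulenone by methyl 1,2-addition at C4 and desilylation. The seven-membered ring is formed last, by an intramolecular Nozaki–Hiyama–Kishi closure of C9–C10 (alkenyl bromide onto aldehyde).
- The cyclisation substrate comes from an anti/Felkin aldol (C5–C6) between the α′-enolate of (S)-4-(1-bromoethenyl)cyclopent-2-enone and a side-chain aldehyde. The five-membered ring is present from the start (enantiopure 4-silyloxycyclopentenone).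
- Side-chain aldehyde: C7–C11 by Ireland–Claisen rearrangement of an (R)-pent-3-en-2-yl 4,4-dimethoxybutanoate; C12–C13 by Felkin-controlled γ-silyloxyallylstannane addition; isobutenyl group by cross-metathesis; C6 aldehyde released from a morpholine amide.

Numbering used in the text: C1/C5 ring fusion, C2=C3, C4 = C(OH)CH3, C6 = CHOH, C7 carries the side chain, C8 = CH2, C9 = CHOH, C10 = C(=CH2); side chain C11 (CHCH3), C12 and C13 (CHOAc), C14=C15.

Assumption: the SMILES is taken as written (trans-fused ring system; 1R,4S,5R,6R,7S,9R,11R,12S,13S), and (3E)-pent-3-en-2-one, methyl 4,4-dimethoxybutanoate, allyl tert-butyldimethylsilyl ether, (S)-4-(tert-butyldimethylsilyloxy)cyclopent-2-enone and the named reagents are bought.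

**Step 1**
Reactants: 1 (3E)-pent-3-en-2-one
Product: 2 (2R,3E)-pent-3-en-2-ol
Conditions: (S)-2-methyl-CBS-oxazaborolidine (10 mol%), catecholborane, toluene, −78 °C; aq NaOH work-up
Reagents that add atoms: none
Why: Corey–Bakshi–Shibata 1,2-reduction, in which hydride is delivered inside the ketone–oxazaborolidine–borane complex to the face that keeps the propenyl group away from the catalyst, giving the R carbinol.

**Step 2**
Reactants: 3 methyl 4,4-dimethoxybutanoate
Product: 4 4,4-dimethoxybutanoic acid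
Conditions: LiOH·H2O, THF/H2O, 0 °C to rt; then 1 M HCl to pH 4 at 0 °C
Reagents that add atoms: lithium hydroxide, [Li+].[OH-]
Why: Ester saponification; the dimethyl acetal is stable to base and to the brief cold acidification.

**Step 3**
Reactants: 2 (2R,3E)-pent-3-en-2-ol; 4 4,4-dimethoxybutanoic acid
Product: 5 (2R,3E)-pent-3-en-2-yl 4,4-dimethoxybutanoate
Conditions: DCC, DMAP (cat.), CH2Cl2, 0 °C to rt
Reagents that add atoms: none
Why: Steglich esterification acylates the oxygen without breaking the carbinol C–O bond, so the R centre is retained.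

**Step 4**
Reactants: 5 (2R,3E)-pent-3-en-2-yl 4,4-dimethoxybutanoate
Product: 8 (2S,3S,4E)-2-(2,2-dimethoxyethyl)-3-methylhex-4-enoic acid, via silyl ketene acetal 6 (not isolated), via trimethylsilyl ester 7 (not isolated)
Conditions: LiN(iPr)2, THF, −78 °C; Me3SiCl/Et3N, −78 °C to rt, then 50 °C; H2O (pH 4 buffer)
Reagents that add atoms: none
Why: Ireland–Claisen rearrangement, in which the kinetic (E)-silyl ketene acetal and the (E)-alkene react through a chair transition state with the carbinol methyl equatorial, transferring the R carbinol chirality to the anti C7/C11 pair (2S,3S).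

**Step 5**
Reactants: 8 (2S,3S,4E)-2-(2,2-dimethoxyethyl)-3-methylhex-4-enoic acid
Product: 9 (2S,3S,4E)-2-(2,2-dimethoxyethyl)-3-methyl-1-(morpholin-4-yl)hex-4-en-1-one
Conditions: morpholine, EDC·HCl, HOBt, CH2Cl2, 0 °C to rt
Reagents that add atoms: morpholine, C1COCCN1
Why: Carbodiimide amide coupling through the HOBt active ester (no α-epimerisation) gives a tertiary amide that serves as a robust latent aldehyde.

**Step 6**
Reactants: 9 (2S,3S,4E)-2-(2,2-dimethoxyethyl)-3-methyl-1-(morpholin-4-yl)hex-4-en-1-one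
Product: 11 (2R,3S)-3-(2,2-dimethoxyethyl)-2-methyl-4-(morpholin-4-yl)-4-oxobutanal, via ozonide 10 (not isolated)
Conditions: O3, CH2Cl2, −78 °C; then PPh3, −78 °C to rt
Reagents that add atoms: ozone, [O-][O+]=O
Why: Ozonolysis (Criegee mechanism) of the only alkene and reductive cleavage of the ozonide give the C12 aldehyde, whose α-methyl centre survives because the crude aldehyde is kept cold and used at once.

**Step 7**
Reactants: 12 tert-butyl(dimethyl)(prop-2-en-1-yloxy)silane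
Product: 14 tributyl[(2Z)-3-{[tert-butyl(dimethyl)silyl]oxy}prop-2-en-1-yl]stannane, via allyllithium 13 (not isolated)
Conditions: sBuLi, THF/HMPA, −78 °C; then Bu3SnCl, −78 °C to rt
Reagents that add atoms: tributyltin chloride, CCCC[Sn](Cl)(CCCC)CCCC
Why: Allylic deprotonation gives the oxygen-coordinated (Z)-oxyallyl anion, which is stannylated at the terminal carbon (γ-substitution).

**Step 8**
Reactants: 11 (2R,3S)-3-(2,2-dimethoxyethyl)-2-methyl-4-(morpholin-4-yl)-4-oxobutanal; 14 tributyl[(2Z)-3-{[tert-butyl(dimethyl)silyl]oxy}prop-2-en-1-yl]stannane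
Product: 15 (2S,3R,4S,5S)-5-{[tert-butyl(dimethyl)silyl]oxy}-2-(2,2-dimethoxyethyl)-4-hydroxy-3-methyl-1-(morpholin-4-yl)hept-6-en-1-one
Conditions: BF3·OEt2 (2.2 equiv), CH2Cl2, −78 °C; aq NaHCO3
Reagents that add atoms: none
Why: Lewis acid-promoted SE2′ allylstannane addition through an open antiperiplanar transition state, in which Felkin–Anh attack anti to the branched C7 substituent sets C12 (S) and the γ-silyloxy stannane gives the syn C12/C13 relationship (C13 S).

**Step 9**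
Reactants: 15 (2S,3R,4S,5S)-5-{[tert-butyl(dimethyl)silyl]oxy}-2-(2,2-dimethoxyethyl)-4-hydroxy-3-methyl-1-(morpholin-4-yl)hept-6-en-1-one
Product: 16 (2S,3R,4S,5S)-2-(2,2-dimethoxyethyl)-4,5-dihydroxy-3-methyl-1-(morpholin-4-yl)hept-6-en-1-one
Conditions: Bu4NF, THF, 0 °C; aq NH4Cl
Reagents that add atoms: none
Why: Fluoride cleaves the Si–O bond only, so no stereocentre is touched and the dimethyl acetal survives.

**Step 10**
Reactants: 16 (2S,3R,4S,5S)-2-(2,2-dimethoxyethyl)-4,5-dihydroxy-3-methyl-1-(morpholin-4-yl)hept-6-en-1-one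
Product: 17 (3S,4S,5R,6S)-6-(2,2-dimethoxyethyl)-5-methyl-7-(morpholin-4-yl)-7-oxohept-1-ene-3,4-diyl diacetate
Conditions: Ac2O, pyridine, DMAP (cat.), CH2Cl2, rt
Reagents that add atoms: acetic anhydride, CC(=O)OC(C)=O
Why: DMAP-catalysed acylation of both secondary hydroxyls installs the two acetates of the target before any ring hydroxyl exists.

**Step 11**
Reactants: 17 (3S,4S,5R,6S)-6-(2,2-dimethoxyethyl)-5-methyl-7-(morpholin-4-yl)-7-oxohept-1-ene-3,4-diyl diacetate
Product: 18 (4S,5S,6R,7S)-7-(2,2-dimethoxyethyl)-2,6-dimethyl-8-(morpholin-4-yl)-8-oxooct-2-ene-4,5-diyl diacetate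
Conditions: second-generation Grubbs catalyst (5 mol%), 2-methylbut-2-ene/CH2Cl2, 40 °C
Reagents that add atoms: 2-methylbut-2-ene, CC=C(C)C
Why: Olefin cross-metathesis of the only terminal alkene with 2-methylbut-2-ene builds the trisubstituted isobutenyl group with loss of propene and touches no stereocentre.

**Step 12**
Reactants: 18 (4S,5S,6R,7S)-7-(2,2-dimethoxyethyl)-2,6-dimethyl-8-(morpholin-4-yl)-8-oxooct-2-ene-4,5-diyl diacetate
Product: 19 (4S,5S,6R,7S)-7-formyl-9,9-dimethoxy-2,6-dimethylnon-2-ene-4,5-diyl diacetate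
Conditions: Cp2Zr(H)Cl (1.8 equiv), THF, rt, 20 min; H2O
Reagents that add atoms: none
Why: Schwartz-reagent reduction of the tertiary amide stops at the aldehyde oxidation level and leaves the acetates, the acetal and the trisubstituted alkene untouched.

**Step 13**
Reactants: 20 (4S)-4-{[tert-butyl(dimethyl)silyl]oxy}cyclopent-2-en-1-one
Product: 22 (4S)-4-[1-(trimethylsilyl)ethenyl]cyclopent-2-en-1-one, via silyloxy ketone 21 (not isolated)
Conditions: CH2=C(SiMe3)MgBr (from the bromide and Mg, THF), CuBr·SMe2 (10 mol%), THF, −78 °C; aq NH4Cl; then DBU, CH2Cl2, 0 °C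
Reagents that add atoms: (1-bromoethenyl)trimethylsilane, C=C(Br)[Si](C)(C)C
Why: Copper-catalysed conjugate addition anti to the silyloxy group followed by E1cB loss of silanol (net anti SN2′-type replacement) gives the S-configured 4-substituted enone.

**Step 14**
Reactants: 22 (4S)-4-[1-(trimethylsilyl)ethenyl]cyclopent-2-en-1-one
Product: 24 (4S)-4-(1-bromoethenyl)cyclopent-2-en-1-one, via dibromide 23 (not isolated)
Conditions: Br2, CH2Cl2, −78 °C; then KF, MeCN/H2O, 0 °C to rt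
Reagents that add atoms: bromine, BrBr
Why: Bromodesilylation, in which Br2 adds to the electron-rich vinylsilane (the enone alkene is deactivated) and fluoride triggers anti elimination of silicon and bromide to give the 2-bromoalkene regiospecifically.

**Step 15**
Reactants: 24 (4S)-4-(1-bromoethenyl)cyclopent-2-en-1-one; 19 (4S,5S,6R,7S)-7-formyl-9,9-dimethoxy-2,6-dimethylnon-2-ene-4,5-diyl diacetate
Product: 26 (4S,5S,6R,7S)-7-{(R)-[(1R,5R)-5-(1-bromoethenyl)-2-oxocyclopent-3-en-1-yl](hydroxy)methyl}-9,9-dimethoxy-2,6-dimethylnon-2-ene-4,5-diyl diacetate, via lithium dienolate 25 (not isolated)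
Conditions: LiN(iPr)2, THF, −78 °C, 30 min; then 19, −78 °C; aq NH4Cl at −78 °C
Reagents that add atoms: none
Why: Directed aldol addition, in which the kinetic α′ lithium enolate reacts trans to the C1 substituent through a Zimmerman–Traxler chair ((E)-enolate, anti C5/C6) that is matched with Felkin–Anh addition to the α-branched aldehyde, setting C5 (R) and C6 (R).

**Step 16**
Reactants: 26 aldol adduct (name as in step 15)
Product: 29 (4S,5S,6R,7S)-7-{(R)-[(1R,5R)-5-(1-bromoethenyl)-2-oxocyclopent-3-en-1-yl][(triethylsilyl)oxy]methyl}-2,6-dimethyl-9-oxonon-2-ene-4,5-diyl diacetate, via triethylsilyl ether 27 (not isolated), via pyridinium salt 28 (not isolated)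
Conditions: Et3SiOTf (3 equiv), 2,6-lutidine, CH2Cl2, −78 to 0 °C; then H2O, rt
Reagents that add atoms: triethylsilyl trifluoromethanesulfonate, CC[Si](CC)(CC)OS(=O)(=O)C(F)(F)F; water, O
Why: O-silylation of the aldol hydroxyl is followed by silyl triflate/lutidine activation of the dimethyl acetal to a pyridinium N,O-acetal that water hydrolyses to the aldehyde, under conditions that leave ketone, acetates and silyl ether alone.

**Step 17**
Reactants: 29 bromovinyl aldehyde (name as in step 16)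
Product: 30 (2R,3S,4S)-2-[(3aR,5R,7S,8R,8aR)-5-hydroxy-4-methylidene-1-oxo-8-[(triethylsilyl)oxy]-1,3a,4,5,6,7,8,8a-octahydroazulen-7-yl]-6-methylhept-5-ene-3,4-diyl diacetate
Conditions: CrCl2 (8 equiv), NiCl2 (2 mol%), DMSO, rt, 0.005 M
Reagents that add atoms: none
Why: Intramolecular Nozaki–Hiyama–Kishi reaction, in which the nickel-catalysed alkenylchromium species adds to the C9 aldehyde and closes the trans-fused seven-membered ring with the new alkoxide pseudo-equatorial, away from the axial C7 side chain (C9 R).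

**Step 18**
Reactants: 30 bicyclic enone (name as in step 17)
Product: 31 (2R,3S,4S)-2-[(1S,3aR,5R,7S,8R,8aR)-1,5-dihydroxy-1-methyl-4-methylidene-8-[(triethylsilyl)oxy]-1,3a,4,5,6,7,8,8a-octahydroazulen-7-yl]-6-methylhept-5-ene-3,4-diyl diacetate
Conditions: MeMgBr (4 equiv), CeCl3 (anhydrous), THF, −78 °C; aq NH4Cl
Reagents that add atoms: methylmagnesium bromide, C[Mg]Br
Why: Cerium chloride-mediated Grignard 1,2-addition to the enone from the face opposite the C5 hydrogen and the C6 silyloxy group gives the C4 S tertiary allylic alcohol (1,3-syn to the C6 oxygen), and the weakly basic reagent spares the acetates at −78 °C.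

**Step 19**
Reactants: 31 tertiary alcohol (name as in step 18)
Product: 32 (2R,3S,4S)-6-methyl-2-[(1S,3aR,5R,7S,8R,8aR)-1,5,8-trihydroxy-1-methyl-4-methylidene-1,3a,4,5,6,7,8,8a-octahydroazulen-7-yl]hept-5-ene-3,4-diyl diacetate
Conditions: HF·pyridine, pyridine, THF, 0 °C
Reagents that add atoms: none
Why: Buffered fluoride desilylation of the C6 triethylsilyl ether leaves the acetates and the tertiary allylic alcohol untouched and gives the target.

**Compound list**
1 | (3E)-pent-3-en-2-one | C/C=C/C(C)=O | starting material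
2 | (2R,3E)-pent-3-en-2-ol | C/C=C/[C@@H](C)O | intermediate
3 | methyl 4,4-dimethoxybutanoate | COC(=O)CCC(OC)OC | starting material
4 | 4,4-dimethoxybutanoic acid | OC(=O)CCC(OC)OC | intermediate
5 | (2R,3E)-pent-3-en-2-yl 4,4-dimethoxybutanoate | C/C=C/[C@@H](C)OC(=O)CCC(OC)OC | intermediate
6 | (E)-trimethylsilyl ketene acetal of 5 (CH2 chain cis to the allyl oxygen) | C/C=C/[C@@H](C)O/C(O[Si](C)(C)C)=C\CC(OC)OC | intermediate
7 | trimethylsilyl (2S,3S,4E)-2-(2,2-dimethoxyethyl)-3-methylhex-4-enoate | C/C=C/[C@H](C)[C@H](CC(OC)OC)C(=O)O[Si](C)(C)C | intermediate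
8 | (2S,3S,4E)-2-(2,2-dimethoxyethyl)-3-methylhex-4-enoic acid | C/C=C/[C@H](C)[C@H](CC(OC)OC)C(=O)O | intermediate
9 | (2S,3S,4E)-2-(2,2-dimethoxyethyl)-3-methyl-1-(morpholin-4-yl)hex-4-en-1-one | C/C=C/[C@H](C)[C@H](CC(OC)OC)C(=O)N1CCOCC1 | intermediate
10 | ozonide of 9 (3-methyl-1,2,4-trioxolan-5-yl in place of the propenyl group) | CC1OOC(O1)[C@H](C)[C@H](CC(OC)OC)C(=O)N2CCOCC2 | intermediate
11 | (2R,3S)-3-(2,2-dimethoxyethyl)-2-methyl-4-(morpholin-4-yl)-4-oxobutanal | O=C[C@H](C)[C@H](CC(OC)OC)C(=O)N1CCOCC1 | intermediate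
12 | tert-butyl(dimethyl)(prop-2-en-1-yloxy)silane | C=CCO[Si](C)(C)C(C)(C)C | starting material
13 | [(2Z)-3-{[tert-butyl(dimethyl)silyl]oxy}prop-2-en-1-yl]lithium | [Li]C/C=C\O[Si](C)(C)C(C)(C)C | intermediate
14 | tributyl[(2Z)-3-{[tert-butyl(dimethyl)silyl]oxy}prop-2-en-1-yl]stannane | CCCC[Sn](CCCC)(CCCC)C/C=C\O[Si](C)(C)C(C)(C)C | intermediate
15 | (2S,3R,4S,5S)-5-{[tert-butyl(dimethyl)silyl]oxy}-2-(2,2-dimethoxyethyl)-4-hydroxy-3-methyl-1-(morpholin-4-yl)hept-6-en-1-one | C=C[C@H](O[Si](C)(C)C(C)(C)C)[C@@H](O)[C@H](C)[C@H](CC(OC)OC)C(=O)N1CCOCC1 | intermediate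
16 | (2S,3R,4S,5S)-2-(2,2-dimethoxyethyl)-4,5-dihydroxy-3-methyl-1-(morpholin-4-yl)hept-6-en-1-one | C=C[C@H](O)[C@@H](O)[C@H](C)[C@H](CC(OC)OC)C(=O)N1CCOCC1 | intermediate
17 | (3S,4S,5R,6S)-6-(2,2-dimethoxyethyl)-5-methyl-7-(morpholin-4-yl)-7-oxohept-1-ene-3,4-diyl diacetate | C=C[C@H](OC(C)=O)[C@@H](OC(C)=O)[C@H](C)[C@H](CC(OC)OC)C(=O)N1CCOCC1 | intermediate
18 | (4S,5S,6R,7S)-7-(2,2-dimethoxyethyl)-2,6-dimethyl-8-(morpholin-4-yl)-8-oxooct-2-ene-4,5-diyl diacetate | CC(C)=C[C@H](OC(C)=O)[C@@H](OC(C)=O)[C@H](C)[C@H](CC(OC)OC)C(=O)N1CCOCC1 | intermediate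
19 | (4S,5S,6R,7S)-7-formyl-9,9-dimethoxy-2,6-dimethylnon-2-ene-4,5-diyl diacetate | CC(C)=C[C@H](OC(C)=O)[C@@H](OC(C)=O)[C@H](C)[C@H](CC(OC)OC)C=O | intermediate
20 | (4S)-4-{[tert-butyl(dimethyl)silyl]oxy}cyclopent-2-en-1-one | O=C1C=C[C@@H](O[Si](C)(C)C(C)(C)C)C1 | starting material
21 | (3S,4S)-4-{[tert-butyl(dimethyl)silyl]oxy}-3-[1-(trimethylsilyl)ethenyl]cyclopentan-1-one (3,4-trans) | O=C1C[C@H](C(=C)[Si](C)(C)C)[C@@H](O[Si](C)(C)C(C)(C)C)C1 | intermediate
22 | (4S)-4-[1-(trimethylsilyl)ethenyl]cyclopent-2-en-1-one | O=C1C=C[C@@H](C(=C)[Si](C)(C)C)C1 | intermediate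
23 | (4S)-4-[1,2-dibromo-1-(trimethylsilyl)ethyl]cyclopent-2-en-1-one (mixture at the new centre) | O=C1C=C[C@@H](C(Br)(CBr)[Si](C)(C)C)C1 | intermediate
24 | (4S)-4-(1-bromoethenyl)cyclopent-2-en-1-one | O=C1C=C[C@@H](C(Br)=C)C1 | intermediate
25 | lithium (3R)-3-(1-bromoethenyl)cyclopenta-1,4-dien-1-olate | [Li]OC1=C[C@H](C(Br)=C)C=C1 | intermediate
26 | (4S,5S,6R,7S)-7-{(R)-[(1R,5R)-5-(1-bromoethenyl)-2-oxocyclopent-3-en-1-yl](hydroxy)methyl}-9,9-dimethoxy-2,6-dimethylnon-2-ene-4,5-diyl diacetate | C=C(Br)[C@@H]1C=CC(=O)[C@H]1[C@H](O)[C@@H](CC(OC)OC)[C@@H](C)[C@H](OC(C)=O)[C@H](C=C(C)C)OC(C)=O | intermediate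
27 | triethylsilyl ether of 26 at the C6 hydroxyl | C=C(Br)[C@@H]1C=CC(=O)[C@H]1[C@H](O[Si](CC)(CC)CC)[C@@H](CC(OC)OC)[C@@H](C)[C@H](OC(C)=O)[C@H](C=C(C)C)OC(C)=O | intermediate
28 | 2,6-dimethylpyridinium N,O-acetal triflate from 27 (C9 bears OCH3 and the pyridinium nitrogen; mixture at C9) | C=C(Br)[C@@H]1C=CC(=O)[C@H]1[C@H](O[Si](CC)(CC)CC)[C@@H](CC(OC)[n+]2c(C)cccc2C)[C@@H](C)[C@H](OC(C)=O)[C@H](C=C(C)C)OC(C)=O.[O-]S(=O)(=O)C(F)(F)F | intermediate
29 | (4S,5S,6R,7S)-7-{(R)-[(1R,5R)-5-(1-bromoethenyl)-2-oxocyclopent-3-en-1-yl][(triethylsilyl)oxy]methyl}-2,6-dimethyl-9-oxonon-2-ene-4,5-diyl diacetate | C=C(Br)[C@@H]1C=CC(=O)[C@H]1[C@H](O[Si](CC)(CC)CC)[C@@H](CC=O)[C@@H](C)[C@H](OC(C)=O)[C@H](C=C(C)C)OC(C)=O | intermediate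
30 | (2R,3S,4S)-2-[(3aR,5R,7S,8R,8aR)-5-hydroxy-4-methylidene-1-oxo-8-[(triethylsilyl)oxy]-1,3a,4,5,6,7,8,8a-octahydroazulen-7-yl]-6-methylhept-5-ene-3,4-diyl diacetate | C=C1[C@H](O)C[C@@H]([C@@H](C)[C@H](OC(C)=O)[C@H](C=C(C)C)OC(C)=O)[C@@H](O[Si](CC)(CC)CC)[C@H]2[C@H]1C=CC2=O | intermediate
31 | (2R,3S,4S)-2-[(1S,3aR,5R,7S,8R,8aR)-1,5-dihydroxy-1-methyl-4-methylidene-8-[(triethylsilyl)oxy]-1,3a,4,5,6,7,8,8a-octahydroazulen-7-yl]-6-methylhept-5-ene-3,4-diyl diacetate | C=C1[C@H](O)C[C@@H]([C@@H](C)[C@H](OC(C)=O)[C@H](C=C(C)C)OC(C)=O)[C@@H](O[Si](CC)(CC)CC)[C@H]2[C@H]1C=C[C@]2(C)O | intermediate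
32 | (2R,3S,4S)-6-methyl-2-[(1S,3aR,5R,7S,8R,8aR)-1,5,8-trihydroxy-1-methyl-4-methylidene-1,3a,4,5,6,7,8,8a-octahydroazulen-7-yl]hept-5-ene-3,4-diyl diacetate | C=C1[C@H](O)C[C@@H]([C@@H](C)[C@H](OC(C)=O)[C@H](C=C(C)C)OC(C)=O)[C@@H](O)[C@H]2[C@H]1C=C[C@]2(C)O | target

**Step count and risks**
Total step count: 19. Longest linear sequence: 15 steps (1, 3, 4, 5, 6, 8, 9, 10, 11, 12, 15, 16, 17, 18, 19).

Step 8 is at risk because BF3 may engage the dimethyl acetal or the amide carbonyl, and the C12 configuration rests on substrate (Felkin) control alone. The fallback sets out from 11 and comes back at 16. It uses reagent-controlled allylboration instead of an open Lewis-acid transition state: the (Z)-γ-(4-methoxybenzyloxy)allyl diisopinocampheylborane, generated from allyl 4-methoxybenzyl ether, sBuLi, (+)-Ipc2BOMe and BF3·OEt2, adds to 11 at −78 °C to give the syn homoallylic alcohol F1. DDQ with molecular sieves closes it oxidatively to the 4-methoxybenzylidene acetal F2, and CSA in methanol releases diol 16 while the C9 dimethyl acetal stays as it is.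

Step 17 is at risk because closure of a seven-membered ring with an alkenyl bromide can be slow, and the C9 configuration is predicted from the ring conformation only. The fallback sets out from 29 and comes back at 31. It sets C9 by oxidation and catalyst-controlled reduction instead of by the cyclisation: if the ring closure gives mainly the C9 epimer F3, this is carried through the methyl addition of step 18 to the epimeric diol F4. MnO2 then oxidises the allylic C9 hydroxyl to the α-methylene ketone F5, which is reduced with (S)-2-methyl-CBS-oxazaborolidine and catecholborane to 31.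

Step 18 is at risk because the organometallic reagent may attack the two acetates, and the facial selectivity at C4 is predicted, not proven. The fallback sets out from 30 and comes back at 32. It accepts loss of the acetates and reinstalls them: the C9 hydroxyl is silylated (Et3SiOTf, 2,6-lutidine) to the bis-silyl ether F6, and excess MeLi/CeCl3 then drives both the ketone addition and the acetate cleavage to completion, giving the triol F7. Ac2O, pyridine and DMAP acetylate only the two secondary side-chain hydroxyls (the ring hydroxyls are silylated or tertiary) to give the diacetate F8, and HF·pyridine removes both silyl groups to give 32.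

**Further compounds**
F1 | step 8 | (2S,3R,4S,5S)-2-(2,2-dimethoxyethyl)-4-hydroxy-5-[(4-methoxyphenyl)methoxy]-3-methyl-1-(morpholin-4-yl)hept-6-en-1-one | C=C[C@H](OCc1ccc(OC)cc1)[C@@H](O)[C@H](C)[C@H](CC(OC)OC)C(=O)N1CCOCC1
F2 | step 8 | (2S,3R)-2-(2,2-dimethoxyethyl)-3-[(4S,5S)-5-ethenyl-2-(4-methoxyphenyl)-1,3-dioxolan-4-yl]-1-(morpholin-4-yl)butan-1-one | C=C[C@@H]1OC(c2ccc(OC)cc2)O[C@H]1[C@H](C)[C@H](CC(OC)OC)C(=O)N3CCOCC3
F3 | step 17 | (2R,3S,4S)-2-[(3aR,5S,7S,8R,8aR)-5-hydroxy-4-methylidene-1-oxo-8-[(triethylsilyl)oxy]-1,3a,4,5,6,7,8,8a-octahydroazulen-7-yl]-6-methylhept-5-ene-3,4-diyl diacetate | C=C1[C@@H](O)C[C@@H]([C@@H](C)[C@H](OC(C)=O)[C@H](C=C(C)C)OC(C)=O)[C@@H](O[Si](CC)(CC)CC)[C@H]2[C@H]1C=CC2=O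
F4 | step 17 | (2R,3S,4S)-2-[(1S,3aR,5S,7S,8R,8aR)-1,5-dihydroxy-1-methyl-4-methylidene-8-[(triethylsilyl)oxy]-1,3a,4,5,6,7,8,8a-octahydroazulen-7-yl]-6-methylhept-5-ene-3,4-diyl diacetate | C=C1[C@@H](O)C[C@@H]([C@@H](C)[C@H](OC(C)=O)[C@H](C=C(C)C)OC(C)=O)[C@@H](O[Si](CC)(CC)CC)[C@H]2[C@H]1C=C[C@]2(C)O
F5 | step 17 | (2R,3S,4S)-2-[(1S,3aR,7S,8R,8aR)-1-hydroxy-1-methyl-4-methylidene-5-oxo-8-[(triethylsilyl)oxy]-1,3a,4,5,6,7,8,8a-octahydroazulen-7-yl]-6-methylhept-5-ene-3,4-diyl diacetate | C=C1C(=O)C[C@@H]([C@@H](C)[C@H](OC(C)=O)[C@H](C=C(C)C)OC(C)=O)[C@@H](O[Si](CC)(CC)CC)[C@H]2[C@H]1C=C[C@]2(C)O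
F6 | step 18 | (2R,3S,4S)-2-[(3aR,5R,7S,8R,8aR)-4-methylidene-1-oxo-5,8-bis[(triethylsilyl)oxy]-1,3a,4,5,6,7,8,8a-octahydroazulen-7-yl]-6-methylhept-5-ene-3,4-diyl diacetate | C=C1[C@H](O[Si](CC)(CC)CC)C[C@@H]([C@@H](C)[C@H](OC(C)=O)[C@H](C=C(C)C)OC(C)=O)[C@@H](O[Si](CC)(CC)CC)[C@H]2[C@H]1C=CC2=O
F7 | step 18 | (1S,3aR,5R,7S,8R,8aR)-7-[(2R,3S,4S)-3,4-dihydroxy-6-methylhept-5-en-2-yl]-1-methyl-4-methylidene-5,8-bis[(triethylsilyl)oxy]-1,3a,4,5,6,7,8,8a-octahydroazulen-1-ol | C=C1[C@H](O[Si](CC)(CC)CC)C[C@@H]([C@@H](C)[C@H](O)[C@H](C=C(C)C)O)[C@@H](O[Si](CC)(CC)CC)[C@H]2[C@H]1C=C[C@]2(C)O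
F8 | step 18 | (2R,3S,4S)-2-[(1S,3aR,5R,7S,8R,8aR)-1-hydroxy-1-methyl-4-methylidene-5,8-bis[(triethylsilyl)oxy]-1,3a,4,5,6,7,8,8a-octahydroazulen-7-yl]-6-methylhept-5-ene-3,4-diyl diacetate | C=C1[C@H](O[Si](CC)(CC)CC)C[C@@H]([C@@H](C)[C@H](OC(C)=O)[C@H](C=C(C)C)OC(C)=O)[C@@H](O[Si](CC)(CC)CC)[C@H]2[C@H]1C=C[C@]2(C)O
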